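**Retrosynthetic overview**

1. Locants: five-membered ring C1 (quaternary C–CH3)–C2–C3 (OAc)–C4 (OH, i-Pr)–C5 (fusion H); seven-membered ring C5–C6 (O-aroyl)–C7=C8 (CH3)–C9–C10 (OH)–C1; α = face of the C1 methyl (cis fusion, H5 α).
2. Feature and key disconnection: the seven-membered ring C5–C10, with its C8 methyl, C7=C8 and C6 oxygen, is a 2-methoxy-4-methylphenyl ring that has taken up C1. Cutting C1–C5 and C1–C10 leads to α-methyl diazoketone 6 (intramolecular Büchner reaction); the cyclopentanone closes first (C1–C5, cyclopropanation) and the seven-membered ring then forms by opening of the norcaradiene C5–C10 bond.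
3. Seven-membered ring after the key step: enol-ether hydrolysis (C6=O, sets C5), C9=C10 epoxidation and Pd/formate opening (C10–OH), Luche reduction and acylation (C6 ester).
4. Five-membered ring: C2 ketone → C3=C4 enone → boryl-copper addition/oxidation (C4–OH) → Rubottom oxidation (C3–OH) → Barton–McCombie removal of the C2 oxygen → C3 acetate, then desilylation.
5. Before the key step: Rh/BINAP conjugate arylation of an enoate sets C4 (which steers C1), then saponification and acylation of diazoethane.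

Key step: step 4

Assumption: (S)-BINAP delivers the aryl group to the α-si face of the (E)-enoate, the sense known for cyclic enones and (E)-crotonates, which corresponds to (3S)-3.
Remark on names: from compound 9 on, "core" means cis-fused 1α,8-dimethyl-4-isopropylbicyclo[5.3.0]decane with the locants of the overview (not von Baeyer locants), 5-H being α. TBSO = tert-butyldimethylsilyloxy, TIPSO = triisopropylsilyloxy, TMSO = trimethylsilyloxy.

**Route**

Step 1
Reactants: 1 2-methoxy-4-methylphenylboronic acid; 2 ethyl (E)-4-methylpent-2-enoate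
Product: 3 ethyl (3S)-3-(2-methoxy-4-methylphenyl)-4-methylpentanoate
Conditions: Rh(acac)(C2H4)2 (3 mol%), (S)-BINAP (3.3 mol%), 1 (2.5 equiv), dioxane/H2O 10:1, 100 °C
Reagents that add atoms: none
Why: Hayashi–Miyaura asymmetric 1,4-addition, in which the aryl–Rh(I)/(S)-BINAP species inserts one enantioface of the (E)-enoate and the oxa-π-allyl rhodium is hydrolysed, so that the benzylic centre C4 is set as (S).

Step 2
Reactants: 3 ethyl (3S)-3-(2-methoxy-4-methylphenyl)-4-methylpentanoate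
Product: 4 (3S)-3-(2-methoxy-4-methylphenyl)-4-methylpentanoic acid
Conditions: LiOH·H2O (3 equiv), THF/MeOH/H2O, rt; 1 M HCl work-up
Reagents that add atoms: lithium hydroxide, [Li+].[OH-]
Why: Ester saponification (BAc2), which cannot touch the non-enolisable β-stereocentre.

Step 3
Reactants: 4 (3S)-3-(2-methoxy-4-methylphenyl)-4-methylpentanoic acid
Product: 6 (5S)-2-diazo-5-(2-methoxy-4-methylphenyl)-6-methylheptan-3-one, via acid chloride 5 (not isolated)
Conditions: (COCl)2 (1.5 equiv), DMF (cat.), CH2Cl2, 0 °C to rt, evaporate; CH3CHN2 (3 equiv, ethereal solution from N-ethyl-N-nitrosourea/KOH), Et2O, −20 to 0 °C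
Reagents that add atoms: diazoethane, CC=[N+]=[N-]
Why: Acylation of a diazoalkane by an acid chloride (first stage of an Arndt–Eistert sequence), which places the diazo group unambiguously on the methyl-bearing carbon while excess diazoethane takes up the HCl.

Step 4
Reactants: 6 (5S)-2-diazo-5-(2-methoxy-4-methylphenyl)-6-methylheptan-3-one
Product: 8 (3S,8aR)-4-methoxy-6,8a-dimethyl-3-(propan-2-yl)-3,8a-dihydroazulen-1(2H)-one, via norcaradiene 7 (not isolated)
Conditions: Rh2(OAc)4 (1 mol%), CH2Cl2, reflux, slow addition of 6 (final 0.01 M)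
Reagents that add atoms: none
Why: Rh2(OAc)4 turns the α-methyl diazoketone into an electrophilic rhodium carbenoid whose carbon C1 cyclopropanates the arene C5–C10 bond (intramolecular Büchner reaction, the closest known case being the cyclisation of 2-diazo-5-arylpentan-3-ones to 8a-methylazulenones). The five-membered ring closes in this cyclopropanation, C1 bonding to the ipso carbon C5 through the C2–C3–C4 tether (exo-type closure onto the arene π bond), and the seven-membered ring then arises not by a cyclisation but by disrotatory 6π electrocyclic opening of the C5–C10 bond of norcaradiene 7. The only new stereocentre, quaternary C1, is controlled by the C4 stereocentre of the tether: the carbenoid adds to the arene face that keeps the C1 methyl anti to the isopropyl group, which gives the 1,4-trans product. Regioselectivity for the unsubstituted ortho bond C5–C10 over the methoxy-bearing bond C5–C6 is steric, and C10 is meta to both donor groups, so that arenium-type substitution to a tetralone is not favoured. Chemoselectivity over 1,5-C–H insertion into the isopropyl methine and over 1,2-hydride shift from the C1 methyl rests on the carboxylate-ligated rhodium catalyst, which favours aromatic addition, and on slow addition at high dilution.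

Step 5
Reactants: 8 (3S,8aR)-4-methoxy-6,8a-dimethyl-3-(propan-2-yl)-3,8a-dihydroazulen-1(2H)-one
Product: 9 4β-isopropyl-core-7,9-diene-2,6-dione
Conditions: 0.5 M aq. HCl, THF, 0 °C
Reagents that add atoms: water, O
Why: Acid hydrolysis of the trienyl methyl ether, in which protonation at C5 gives a dienyl oxocarbenium ion that water turns into the C6 ketone; the proton enters on the α face of C5 (flanked by C1–CH3 and C4–H rather than by isopropyl and C10), so H5 ends cis to the C1 methyl, and cold dilute acid avoids both acid rearrangement of the norcaradiene form and enolisation at C5.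

Step 6
Reactants: 9 4β-isopropyl-core-7,9-diene-2,6-dione
Product: 10 9α,10α-epoxy-4β-isopropyl-core-7-ene-2,6-dione
Conditions: dimethyldioxirane (1.2 equiv, acetone solution), CH2Cl2, 0 °C
Reagents that add atoms: dimethyldioxirane, CC1(C)OO1
Why: Electrophilic epoxidation of a 2,4-dienone at its γ,δ-alkene C9=C10, which is less deactivated than the α,β-alkene C7=C8, with a neutral oxidant that cannot cause Baeyer–Villiger reaction at C2 or epimerise C5; attack on the α face, away from the five-membered ring that covers the β face of the seven-membered ring, sets C10 (and transient C9).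

Step 7
Reactants: 10 9α,10α-epoxy-4β-isopropyl-core-7-ene-2,6-dione
Product: 11 10α-hydroxy-4β-isopropyl-core-7-ene-2,6-dione
Conditions: Pd2(dba)3·CHCl3 (2.5 mol%), n-Bu3P (5 mol%), HCO2H (5 equiv), Et3N (2 equiv), dioxane, rt
Reagents that add atoms: none
Why: Tsuji–Shimizu hydrogenolysis of an alkenyl epoxide, in which Pd(0) ionises the allylic C9–O bond and the hydride from formate is delivered to C9 so that the C7=C8 enone stays conjugated, while the C10–O bond and its α configuration are untouched.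

Step 8
Reactants: 11 10α-hydroxy-4β-isopropyl-core-7-ene-2,6-dione
Product: 12 10α-TBSO-4β-isopropyl-core-7-ene-2,6-dione
Conditions: TBSOTf (1.3 equiv), 2,6-lutidine (2.5 equiv), CH2Cl2, −78 °C
Reagents that add atoms: tert-butyldimethylsilyl triflate, CC(C)(C)[Si](C)(C)OS(=O)(=O)C(F)(F)F
Why: Silylation of the hindered secondary alcohol with a silyl triflate and a non-nucleophilic base, cold enough that neither ketone is enol-silylated and C5 is not epimerised.

Step 9
Reactants: 12 10α-TBSO-4β-isopropyl-core-7-ene-2,6-dione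
Product: 13 6β-hydroxy-10α-TBSO-4β-isopropyl-core-7-en-2-one
Conditions: NaBH4 (1.0 equiv), CeCl3·7H2O (1.2 equiv), MeOH, −78 °C
Reagents that add atoms: none
Why: Luche 1,2-reduction, which takes the cerium-activated C6 enone in preference to the neopentyl C2 cyclopentanone (intrinsically slow toward borohydride) and delivers hydride to the convex α face of the cis-fused bicycle, anti to the five-membered ring and its β-isopropyl group, to set the 6β-alcohol.

Step 10
Reactants: 14 4-hydroxybenzoic acid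
Product: 16 4-(triisopropylsilyloxy)benzoic acid, via silyl ester 15 (not isolated)
Conditions: TIPSCl (2.2 equiv), imidazole (4.5 equiv), DMF, rt; then AcOH/THF/H2O 3:1:1, rt
Reagents that add atoms: triisopropylsilyl chloride, CC(C)[Si](Cl)(C(C)C)C(C)C
Why: Exhaustive silylation followed by selective hydrolysis of the labile silyl ester, which leaves the acid-stable aryl silyl ether in place.

Step 11
Reactants: 13 6β-hydroxy-10α-TBSO-4β-isopropyl-core-7-en-2-one; 16 4-(triisopropylsilyloxy)benzoic acid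
Product: 17 6β-[4-(TIPSO)benzoyloxy]-10α-TBSO-4β-isopropyl-core-7-en-2-one
Conditions: 16 (1.5 equiv), DCC (1.6 equiv), DMAP (0.5 equiv), CH2Cl2, rt
Reagents that add atoms: none
Why: Steglich esterification of the only free hydroxyl group, which acylates on oxygen and so retains the C6 configuration.

Step 12
Reactants: 17 6β-[4-(TIPSO)benzoyloxy]-10α-TBSO-4β-isopropyl-core-7-en-2-one
Product: 19 6β-[4-(TIPSO)benzoyloxy]-10α-TBSO-4-isopropyl-core-3,7-dien-2-one, via TMS enol ether 18 (not isolated)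
Conditions: TMSOTf (1.5 equiv), Et3N (3 equiv), CH2Cl2, 0 °C; solvent exchange; Pd(OAc)2 (1.1 equiv), MeCN, rt
Reagents that add atoms: none
Why: Ito–Saegusa oxidation, in which the C2 ketone can enolise only toward C3 (C1 is quaternary) and β-hydride elimination from the palladium enolate removes H4, giving the C3=C4 enone now that C6 is no longer a ketone and C5 cannot enolise into a 1,4-enedione.

Step 13
Reactants: 19 6β-[4-(TIPSO)benzoyloxy]-10α-TBSO-4-isopropyl-core-3,7-dien-2-one
Product: 21 4α-hydroxy-6β-[4-(TIPSO)benzoyloxy]-10α-TBSO-4β-isopropyl-core-7-en-2-one, via C4 pinacol boronate 20 (not isolated)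
Conditions: CuCl, NaOt-Bu, Xantphos (10 mol% each), B2pin2 (1.5 equiv), MeOH (2 equiv), THF, rt; then NaBO3·4H2O (5 equiv), THF/H2O, rt
Reagents that add atoms: sodium perborate, [Na+].[O-]OB=O
Why: Copper-catalysed conjugate borylation of a β,β-disubstituted enone followed by stereoretentive C–B oxidation, in which the nucleophilic boryl-copper reacts only with the enone and not with C7=C8 and adds to the convex α face, so that the tertiary C4–OH is α and the isopropyl group β.

Step 14
Reactants: 21 4α-hydroxy-6β-[4-(TIPSO)benzoyloxy]-10α-TBSO-4β-isopropyl-core-7-en-2-one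
Product: 24 3α,4α-dihydroxy-6β-[4-(TIPSO)benzoyloxy]-10α-TBSO-4β-isopropyl-core-7-en-2-one, via bis-TMS enol ether 22 (not isolated), via silyloxy epoxide 23 (not isolated)
Conditions: TMSOTf (3 equiv), Et3N (5 equiv), CH2Cl2, 0 °C; dimethyldioxirane (1.1 equiv), acetone/CH2Cl2, −78 to −20 °C; PPTS, MeOH, 0 °C
Reagents that add atoms: dimethyldioxirane, CC1(C)OO1
Why: Rubottom oxidation, in which the electron-rich silyl enol ether is oxidised far faster than the ester-deactivated C7=C8 alkene and from the convex α face (the β face carries the seven-membered ring and the isopropyl group), so that the new C3–OH is α and cis to C4–OH.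

Step 15
Reactants: 24 3α,4α-dihydroxy-6β-[4-(TIPSO)benzoyloxy]-10α-TBSO-4β-isopropyl-core-7-en-2-one
Product: 25 3α,4α-O-isopropylidene-6β-[4-(TIPSO)benzoyloxy]-10α-TBSO-4β-isopropyl-core-7-en-2-one
Conditions: 2-methoxypropene (5 equiv), PPTS (10 mol%), CH2Cl2, 0 °C to rt
Reagents that add atoms: 2-methoxypropene, COC(C)=C
Why: Acetonide formation, possible only for the cis-diol, which protects both hydroxyl groups under neutral-to-weakly-acidic conditions that do not enolise the β-hydroxy ketone.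

Step 16
Reactants: 25 3α,4α-O-isopropylidene-6β-[4-(TIPSO)benzoyloxy]-10α-TBSO-4β-isopropyl-core-7-en-2-one
Product: 26 2α-hydroxy-3α,4α-O-isopropylidene-6β-[4-(TIPSO)benzoyloxy]-10α-TBSO-4β-isopropyl-core-7-ene
Conditions: NaBH4 (3 equiv), MeOH/THF, 0 °C to rt
Reagents that add atoms: none
Why: Borohydride reduction of the only ketone with the aryl ester untouched; hydride is expected anti to the C1 methyl and the cis-fused dioxolane (2α-alcohol), and this centre is removed in step 18, so either epimer serves.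

Step 17
Reactants: 26 2α-hydroxy-3α,4α-O-isopropylidene-6β-[4-(TIPSO)benzoyloxy]-10α-TBSO-4β-isopropyl-core-7-ene
Product: 27 2α-O-(imidazol-1-ylthiocarbonyl)-3α,4α-O-isopropylidene-6β-[4-(TIPSO)benzoyloxy]-10α-TBSO-4β-isopropyl-core-7-ene
Conditions: 1,1'-thiocarbonyldiimidazole (3 equiv), DMAP (0.5 equiv), 1,2-dichloroethane, 70 °C
Reagents that add atoms: 1,1'-thiocarbonyldiimidazole, S=C(n1ccnc1)n1ccnc1
Why: Thioacylation of the hindered secondary alcohol under non-basic conditions (first half of the Barton–McCombie deoxygenation), which avoids alkoxide-mediated acyl transfer from C6.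

Step 18
Reactants: 27 2α-O-(imidazol-1-ylthiocarbonyl)-3α,4α-O-isopropylidene-6β-[4-(TIPSO)benzoyloxy]-10α-TBSO-4β-isopropyl-core-7-ene
Product: 28 3α,4α-O-isopropylidene-6β-[4-(TIPSO)benzoyloxy]-10α-TBSO-4β-isopropyl-core-7-ene
Conditions: n-Bu3SnH (3 equiv, 0.1 M), AIBN (0.2 equiv), toluene, 100 °C
Reagents that add atoms: none
Why: Barton–McCombie radical deoxygenation, in which the secondary C2 radical does not expel the β-alkoxy oxygen and is reduced by the concentrated stannane before any transannular addition to C7=C8.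

Step 19
Reactants: 28 3α,4α-O-isopropylidene-6β-[4-(TIPSO)benzoyloxy]-10α-TBSO-4β-isopropyl-core-7-ene
Product: 29 3α,4α-dihydroxy-6β-[4-(TIPSO)benzoyloxy]-10α-TBSO-4β-isopropyl-core-7-ene
Conditions: AcOH/H2O 4:1, 40 °C
Reagents that add atoms: none
Why: Mild acid hydrolysis of the acetonide, which the hindered secondary TBS ether, the aryl TIPS ether and the allylic ester should survive.

Step 20
Reactants: 29 3α,4α-dihydroxy-6β-[4-(TIPSO)benzoyloxy]-10α-TBSO-4β-isopropyl-core-7-ene
Product: 30 3α-acetoxy-4α-hydroxy-6β-[4-(TIPSO)benzoyloxy]-10α-TBSO-4β-isopropyl-core-7-ene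
Conditions: Ac2O (3 equiv), pyridine, DMAP (10 mol%), CH2Cl2, 0 °C to rt
Reagents that add atoms: acetic anhydride, CC(=O)OC(C)=O
Why: Acetylation of the secondary C3 hydroxyl in preference to the tertiary C4 hydroxyl, the other two hydroxyl groups being silylated.

Step 21
Reactants: 30 3α-acetoxy-4α-hydroxy-6β-[4-(TIPSO)benzoyloxy]-10α-TBSO-4β-isopropyl-core-7-ene
Product: 31 CNP0146780.2 (3α-acetoxy-4α,10α-dihydroxy-6β-(4-hydroxybenzoyloxy)-4β-isopropyl-core-7-ene)
Conditions: TBAF (4 equiv), AcOH (4 equiv), THF, 0 to 35 °C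
Reagents that add atoms: none
Why: Fluoride-mediated cleavage of the aryl TIPS and secondary TBS ethers, buffered with acetic acid so that the acetate and the allylic aryl ester neither migrate nor hydrolyse.

**Compound list**

1 | 2-methoxy-4-methylphenylboronic acid | COc1cc(C)ccc1B(O)O | starting material
2 | ethyl (E)-4-methylpent-2-enoate | CCOC(=O)/C=C/C(C)C | starting material
3 | ethyl (3S)-3-(2-methoxy-4-methylphenyl)-4-methylpentanoate | COc1cc(C)ccc1[C@H](C(C)C)CC(=O)OCC | intermediate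
4 | (3S)-3-(2-methoxy-4-methylphenyl)-4-methylpentanoic acid | COc1cc(C)ccc1[C@H](C(C)C)CC(=O)O | intermediate
5 | (3S)-3-(2-methoxy-4-methylphenyl)-4-methylpentanoyl chloride | COc1cc(C)ccc1[C@H](C(C)C)CC(=O)Cl | intermediate (not isolated)
6 | (5S)-2-diazo-5-(2-methoxy-4-methylphenyl)-6-methylheptan-3-one | COc1cc(C)ccc1[C@H](C(C)C)CC(=O)C(C)=[N+]=[N-] | intermediate
7 | norcaradiene tautomer of 8 (cyclopropane C1–C5–C10, diene C6=C7–C8=C9, C1 methyl syn to the diene ring, isopropyl trans to it) | COC1=CC(C)=C[C@@H]2[C@@]3(C)C(=O)C[C@@H](C(C)C)[C@@]123 | intermediate (not isolated)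
8 | (3S,8aR)-4-methoxy-6,8a-dimethyl-3-(propan-2-yl)-3,8a-dihydroazulen-1(2H)-one | COC1=C2[C@H](C(C)C)CC(=O)[C@]2(C)C=CC(C)=C1 | intermediate
9 | 4β-isopropyl-core-7,9-diene-2,6-dione | O=C1C=C(C)C=C[C@@]2(C)C(=O)C[C@@H](C(C)C)[C@@H]12 | intermediate
10 | 9α,10α-epoxy-4β-isopropyl-core-7-ene-2,6-dione | O=C1C=C(C)[C@@H]3O[C@@H]3[C@@]2(C)C(=O)C[C@@H](C(C)C)[C@@H]12 | intermediate
11 | 10α-hydroxy-4β-isopropyl-core-7-ene-2,6-dione | O=C1C=C(C)C[C@H](O)[C@@]2(C)C(=O)C[C@@H](C(C)C)[C@@H]12 | intermediate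
12 | 10α-TBSO-4β-isopropyl-core-7-ene-2,6-dione | O=C1C=C(C)C[C@H](O[Si](C)(C)C(C)(C)C)[C@@]2(C)C(=O)C[C@@H](C(C)C)[C@@H]12 | intermediate
13 | 6β-hydroxy-10α-TBSO-4β-isopropyl-core-7-en-2-one | O[C@H]1C=C(C)C[C@H](O[Si](C)(C)C(C)(C)C)[C@@]2(C)C(=O)C[C@@H](C(C)C)[C@@H]12 | intermediate
14 | 4-hydroxybenzoic acid | O=C(O)c1ccc(O)cc1 | starting material
15 | triisopropylsilyl 4-(triisopropylsilyloxy)benzoate | CC(C)[Si](OC(=O)c1ccc(O[Si](C(C)C)(C(C)C)C(C)C)cc1)(C(C)C)C(C)C | intermediate (not isolated)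
16 | 4-(triisopropylsilyloxy)benzoic acid | O=C(O)c1ccc(O[Si](C(C)C)(C(C)C)C(C)C)cc1 | intermediate
17 | 6β-[4-(TIPSO)benzoyloxy]-10α-TBSO-4β-isopropyl-core-7-en-2-one | O=C(c1ccc(O[Si](C(C)C)(C(C)C)C(C)C)cc1)O[C@H]1C=C(C)C[C@H](O[Si](C)(C)C(C)(C)C)[C@@]2(C)C(=O)C[C@@H](C(C)C)[C@@H]12 | intermediate
18 | 2-TMSO-6β-[4-(TIPSO)benzoyloxy]-10α-TBSO-4β-isopropyl-core-2,7-diene | O=C(c1ccc(O[Si](C(C)C)(C(C)C)C(C)C)cc1)O[C@H]1C=C(C)C[C@H](O[Si](C)(C)C(C)(C)C)[C@@]2(C)C(O[Si](C)(C)C)=C[C@@H](C(C)C)[C@@H]12 | intermediate (not isolated)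
19 | 6β-[4-(TIPSO)benzoyloxy]-10α-TBSO-4-isopropyl-core-3,7-dien-2-one | O=C(c1ccc(O[Si](C(C)C)(C(C)C)C(C)C)cc1)O[C@H]1C=C(C)C[C@H](O[Si](C)(C)C(C)(C)C)[C@@]2(C)C(=O)C=C(C(C)C)[C@@H]12 | intermediate
20 | 4α-(pinacolboryl)-6β-[4-(TIPSO)benzoyloxy]-10α-TBSO-4β-isopropyl-core-7-en-2-one | O=C(c1ccc(O[Si](C(C)C)(C(C)C)C(C)C)cc1)O[C@H]1C=C(C)C[C@H](O[Si](C)(C)C(C)(C)C)[C@@]2(C)C(=O)C[C@@](B3OC(C)(C)C(C)(C)O3)(C(C)C)[C@@H]12 | intermediate (not isolated)
21 | 4α-hydroxy-6β-[4-(TIPSO)benzoyloxy]-10α-TBSO-4β-isopropyl-core-7-en-2-one | O=C(c1ccc(O[Si](C(C)C)(C(C)C)C(C)C)cc1)O[C@H]1C=C(C)C[C@H](O[Si](C)(C)C(C)(C)C)[C@@]2(C)C(=O)C[C@@](O)(C(C)C)[C@@H]12 | intermediate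
22 | 2,4α-bis(TMSO)-6β-[4-(TIPSO)benzoyloxy]-10α-TBSO-4β-isopropyl-core-2,7-diene | O=C(c1ccc(O[Si](C(C)C)(C(C)C)C(C)C)cc1)O[C@H]1C=C(C)C[C@H](O[Si](C)(C)C(C)(C)C)[C@@]2(C)C(O[Si](C)(C)C)=C[C@@](O[Si](C)(C)C)(C(C)C)[C@@H]12 | intermediate (not isolated)
23 | 2α,3α-epoxy-2β,4α-bis(TMSO)-6β-[4-(TIPSO)benzoyloxy]-10α-TBSO-4β-isopropyl-core-7-ene | O=C(c1ccc(O[Si](C(C)C)(C(C)C)C(C)C)cc1)O[C@H]1C=C(C)C[C@H](O[Si](C)(C)C(C)(C)C)[C@@]2(C)[C@]3(O[Si](C)(C)C)O[C@@H]3[C@@](O[Si](C)(C)C)(C(C)C)[C@@H]12 | intermediate (not isolated)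
24 | 3α,4α-dihydroxy-6β-[4-(TIPSO)benzoyloxy]-10α-TBSO-4β-isopropyl-core-7-en-2-one | O=C(c1ccc(O[Si](C(C)C)(C(C)C)C(C)C)cc1)O[C@H]1C=C(C)C[C@H](O[Si](C)(C)C(C)(C)C)[C@@]2(C)C(=O)[C@H](O)[C@@](O)(C(C)C)[C@@H]12 | intermediate
25 | 3α,4α-O-isopropylidene-6β-[4-(TIPSO)benzoyloxy]-10α-TBSO-4β-isopropyl-core-7-en-2-one | O=C(c1ccc(O[Si](C(C)C)(C(C)C)C(C)C)cc1)O[C@H]1C=C(C)C[C@H](O[Si](C)(C)C(C)(C)C)[C@@]2(C)C(=O)[C@@H]3OC(C)(C)O[C@]3(C(C)C)[C@@H]12 | intermediate
26 | 2α-hydroxy-3α,4α-O-isopropylidene-6β-[4-(TIPSO)benzoyloxy]-10α-TBSO-4β-isopropyl-core-7-ene | O=C(c1ccc(O[Si](C(C)C)(C(C)C)C(C)C)cc1)O[C@H]1C=C(C)C[C@H](O[Si](C)(C)C(C)(C)C)[C@@]2(C)[C@H](O)[C@@H]3OC(C)(C)O[C@]3(C(C)C)[C@@H]12 | intermediate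
27 | 2α-O-(imidazol-1-ylthiocarbonyl)-3α,4α-O-isopropylidene-6β-[4-(TIPSO)benzoyloxy]-10α-TBSO-4β-isopropyl-core-7-ene | O=C(c1ccc(O[Si](C(C)C)(C(C)C)C(C)C)cc1)O[C@H]1C=C(C)C[C@H](O[Si](C)(C)C(C)(C)C)[C@@]2(C)[C@H](OC(=S)n4ccnc4)[C@@H]3OC(C)(C)O[C@]3(C(C)C)[C@@H]12 | intermediate
28 | 3α,4α-O-isopropylidene-6β-[4-(TIPSO)benzoyloxy]-10α-TBSO-4β-isopropyl-core-7-ene (C2 = CH2) | O=C(c1ccc(O[Si](C(C)C)(C(C)C)C(C)C)cc1)O[C@H]1C=C(C)C[C@H](O[Si](C)(C)C(C)(C)C)[C@@]2(C)C[C@@H]3OC(C)(C)O[C@]3(C(C)C)[C@@H]12 | intermediate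
29 | 3α,4α-dihydroxy-6β-[4-(TIPSO)benzoyloxy]-10α-TBSO-4β-isopropyl-core-7-ene | O=C(c1ccc(O[Si](C(C)C)(C(C)C)C(C)C)cc1)O[C@H]1C=C(C)C[C@H](O[Si](C)(C)C(C)(C)C)[C@@]2(C)C[C@H](O)[C@@](O)(C(C)C)[C@@H]12 | intermediate
30 | 3α-acetoxy-4α-hydroxy-6β-[4-(TIPSO)benzoyloxy]-10α-TBSO-4β-isopropyl-core-7-ene | O=C(c1ccc(O[Si](C(C)C)(C(C)C)C(C)C)cc1)O[C@H]1C=C(C)C[C@H](O[Si](C)(C)C(C)(C)C)[C@@]2(C)C[C@H](OC(C)=O)[C@@](O)(C(C)C)[C@@H]12 | intermediate
31 | CNP0146780.2 | CC(=O)O[C@H]1C[C@]2(C)[C@@H](O)CC(C)=C[C@H](OC(=O)c3ccc(O)cc3)[C@@H]2[C@]1(O)C(C)C | target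

**Step count**

Total: 21 steps. Longest linear sequence: 20 steps (steps 1–9 and 11–21); step 10 is a one-step branch.

**Three steps most likely to fail**

Step 6. The oxidant may approach C9=C10 from the β face instead of the α face, which would give the C10 epimer. The fallback sets out from 9 and turns the same facial preference around by the halohydrin route. NBS in THF/H2O at 0 °C forms the bromonium ion on the face that the epoxidant prefers, and water opens it anti to give the trans-bromohydrin 10β-bromo-9α-hydroxy-4β-isopropyl-core-7-ene-2,6-dione F1 (the regioisomeric bromohydrin would close to the same epoxide). Ag2O in THF then closes the 9α-oxygen onto C10 with inversion, and the route is rejoined at α-epoxide 10.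

Step 9. Hydride may be delivered to the β face of C6, for example if the 10α-silyloxy group screens the α face across the ring, which would give the 6α-alcohol. The fallback sets out from 12: the epimeric alcohol 6α-hydroxy-10α-TBSO-4β-isopropyl-core-7-en-2-one F2 is not discarded but esterified with inversion under Mitsunobu conditions (acid 16, PPh3, DIAD, toluene, 0 °C). This returns directly to ester 17, and step 11 is then not needed.

Step 13. The boryl-copper species may fail to add to the hindered β-carbon C4 (β-isopropyl, next to the ring fusion), or the alkoxide may start a vinylogous elimination of the C6 ester through C5. The fallback sets out from 19: Weitz–Scheffer epoxidation (t-BuOOH, DBU, CH2Cl2, 0 °C) attacks only the enone, from the α face, and gives 3α,4α-epoxy-6β-[4-(TIPSO)benzoyloxy]-10α-TBSO-4β-isopropyl-core-7-en-2-one F3. SmI2 (THF/MeOH, −78 °C) then cleaves its C3–O bond and the route is rejoined at β-hydroxy ketone 21.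

**Further compounds**

F1 | step 6 | 10β-bromo-9α-hydroxy-4β-isopropyl-core-7-ene-2,6-dione | O=C1C=C(C)[C@H](O)[C@@H](Br)[C@@]2(C)C(=O)C[C@@H](C(C)C)[C@@H]12
F2 | step 9 | 6α-hydroxy-10α-TBSO-4β-isopropyl-core-7-en-2-one | O[C@@H]1C=C(C)C[C@H](O[Si](C)(C)C(C)(C)C)[C@@]2(C)C(=O)C[C@@H](C(C)C)[C@@H]12
F3 | step 13 | 3α,4α-epoxy-6β-[4-(TIPSO)benzoyloxy]-10α-TBSO-4β-isopropyl-core-7-en-2-one | O=C(c1ccc(O[Si](C(C)C)(C(C)C)C(C)C)cc1)O[C@H]1C=C(C)C[C@H](O[Si](C)(C)C(C)(C)C)[C@@]2(C)C(=O)[C@@H]3O[C@]3(C(C)C)[C@@H]12
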